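**Plan**

- Retrosynthesis: the furanone ring is opened last at O1–C5 and C2–C3, which returns CO2 and an acyclic α′-tosyloxy ethyl ketone. The chain is then cut at the diene single bond C4′–C5′ (Suzuki), the ketone at its ethyl group (Weinreb amide) and the furan at its ring–CH2 bond (Negishi).
- Enabling feature: the ring is a β-keto-γ-lactone. C3 lies between the C2 lactone carbonyl and the C4 enol carbon, so it is an enolate carbon that can take up CO2. C5 is the other α carbon of the same C4 ketone and can carry a sulfonate, five atoms away from the new carboxylate oxygen.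
- Forward: fragment 1 (C5′–C13′ with the furan, vinyl iodide 13) from (S)-citronellyl bromide, steps 1–6. Fragment 2 (ring C4 to chain C4′, alkenylboronate 25) from (R)-β-citronellene, steps 7–12. Suzuki union (13), ethyl ketone (14), tosylate (15). The furanone, the only ring made in the route, closes in step 16.
- Stereochemistry: C2′ and C10′ come from the two citronellyl chiral-pool materials. The carbinol is set 2S by auxiliary-controlled enolate hydroxylation and inverted to 5R in the ring closure. 3′E comes from cross-metathesis and 5′E from syn-methylalumination; both are kept in the coupling.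

Key step: step 16

Remark: both citronellyl starting materials are taken at the enantiomeric purity of the best commercial grades; the target is written as its 4-hydroxy (enol) tautomer.

**Step 1**
Reactants: 1 (S)-citronellyl bromide [(6S)-8-bromo-2,6-dimethyloct-2-ene]; 2 tri(propan-2-yl)(prop-1-yn-1-yl)silane
Product: 4 [(6R)-6,10-dimethylundec-9-en-1-yn-1-yl]tri(propan-2-yl)silane, via propargyllithium 3 (not isolated)
Conditions: 2, n-BuLi, THF, −20 °C; then 1, DMPU, −78 °C → rt
Reagents that add atoms: none
Why: SN2 propargylation of a primary bromide by the lithium reagent of a bulky 1-silylpropyne should give the chain-extended silylalkyne without allene formation and leaves the remote stereocenter untouched.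

**Step 2**
Reactants: 4
Product: 6 (4R)-4-methyl-9-[tri(propan-2-yl)silyl]non-8-yn-1-ol, via aldehyde 5 (not isolated)
Conditions: O3, CH2Cl2/MeOH, −78 °C (Sudan red 7B end point); then NaBH4, −78 °C → rt
Reagents that add atoms: ozone, [O-][O+]=O
Why: Ozonolysis attacks the electron-rich trisubstituted alkene much faster than the silyl-capped alkyne, and reductive work-up with NaBH4 should give the primary alcohol directly.

**Step 3**
Reactants: 6
Product: 7 [(6R)-9-iodo-6-methylnon-1-yn-1-yl]tri(propan-2-yl)silane
Conditions: I2, PPh3, imidazole, CH2Cl2, 0 °C → rt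
Reagents that add atoms: iodine, II
Why: Appel-type iodination converts the primary alcohol to the iodide under neutral conditions that do not touch the silylalkyne.

**Step 4**
Reactants: 7; 8 3-bromofuran
Product: 10 [(6S)-9-(furan-3-yl)-6-methylnon-1-yn-1-yl]tri(propan-2-yl)silane, via alkylzinc iodide 9 (not isolated)
Conditions: Zn dust, LiCl, THF, 40 °C; then 8, Pd(OAc)2 (2 mol %), SPhos (4 mol %), THF, rt → 50 °C
Reagents that add atoms: none
Why: Negishi sp3–sp2 cross-coupling, in which LiCl-assisted zinc insertion into the primary iodide gives an alkylzinc that should couple with the heteroaryl bromide under Pd/biarylphosphine catalysis without chain isomerization.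

**Step 5**
Reactants: 10
Product: 11 3-[(4R)-4-methylnon-8-yn-1-yl]furan
Conditions: Bu4NF, THF, 0 °C → rt
Reagents that add atoms: none
Why: Fluoride-induced protodesilylation of the alkynylsilane frees the terminal alkyne, and the furan is inert to fluoride.

**Step 6**
Reactants: 11
Product: 13 3-[(4S,8E)-9-iodo-4,8-dimethylnon-8-en-1-yl]furan, via alkenylalane 12 (not isolated)
Conditions: AlMe3, Cp2ZrCl2, CH2Cl2, 0 °C → rt; then I2, THF, −30 → 0 °C
Reagents that add atoms: trimethylaluminium, C[Al](C)C; iodine, II
Why: Negishi zirconium-catalysed methylalumination adds methyl and aluminium syn across the terminal alkyne with aluminium at the terminus, and iodinolysis of the alkenyl–aluminium bond with retention should give the E trisubstituted iodide.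

**Step 7**
Reactants: 14 (R)-β-citronellene [(3R)-3,7-dimethylocta-1,6-diene]
Product: 16 (4R)-4-methylhex-5-enal, via epoxide 15 (not isolated)
Conditions: mCPBA, CH2Cl2, 0 °C; then H5IO6, THF/Et2O, 0 °C → rt
Reagents that add atoms: mCPBA, OOC(=O)c1cccc(Cl)c1
Why: Peracid epoxidation is selective for the trisubstituted over the monosubstituted alkene, and periodic acid opens and cleaves the epoxide to the aldehyde without touching the allylic stereocenter.

**Step 8**
Reactants: 16
Product: 17 (4R)-4-methylhex-5-enoic acid
Conditions: NaClO2, NaH2PO4, 2-methylbut-2-ene, t-BuOH/H2O, rt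
Reagents that add atoms: sodium chlorite, [Na+].[O-]Cl=O
Why: Pinnick oxidation with a hypochlorite scavenger converts the aldehyde to the acid without affecting the vinyl group.

**Step 9**
Reactants: 17; 18 (4S)-4-benzyl-1,3-oxazolidin-2-one
Product: 20 (4S)-4-benzyl-3-[(4R)-4-methylhex-5-enoyl]-1,3-oxazolidin-2-one, via mixed anhydride 19 (not isolated)
Conditions: t-BuCOCl, Et3N, THF, −20 °C; then 18, LiCl, −20 °C → rt
Reagents that add atoms: none
Why: N-Acylation of the Evans oxazolidinone through the mixed pivalic anhydride attaches the auxiliary in one pot.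

**Step 10**
Reactants: 20
Product: 22 (4S)-4-benzyl-3-[(2S,4R)-2-hydroxy-4-methylhex-5-enoyl]-1,3-oxazolidin-2-one, via sodium enolate 21 (not isolated)
Conditions: NaN(SiMe3)2, THF, −78 °C; then 2-(phenylsulfonyl)-3-phenyloxaziridine, −78 °C; AcOH quench
Reagents that add atoms: 2-(phenylsulfonyl)-3-phenyloxaziridine (Davis oxaziridine), O=S(=O)(N1OC1c1ccccc1)c1ccccc1
Why: Evans asymmetric enolate hydroxylation, in which the chelated Z sodium enolate is oxidized on the face opposite the benzyl group (the same face as in alkylation and azidation), should set the 2S carbinol independently of the remote methyl center.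

**Step 11**
Reactants: 22
Product: 23 (2S,4R)-2-hydroxy-N-methoxy-N,4-dimethylhex-5-enamide
Conditions: MeNH(OMe)·HCl, AlMe3, CH2Cl2, −15 → 0 °C; aqueous Rochelle salt
Reagents that add atoms: N,O-dimethylhydroxylamine hydrochloride, CNOC.Cl
Why: Weinreb transamidation with the aluminium amide cleaves the exocyclic imide carbonyl selectively and returns the auxiliary without epimerization.

**Step 12**
Reactants: 23; 24 4,4,5,5-tetramethyl-2-vinyl-1,3,2-dioxaborolane
Product: 25 (2S,4R,5E)-2-hydroxy-N-methoxy-N,4-dimethyl-6-(4,4,5,5-tetramethyl-1,3,2-dioxaborolan-2-yl)hex-5-enamide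
Conditions: second-generation Grubbs catalyst RuCl2(=CHPh)(PCy3)(H2IMes) (5 mol %), CH2Cl2, 40 °C
Reagents that add atoms: none
Why: Olefin cross-metathesis of a terminal alkene with the vinylboronate should give the E alkenylboronate under thermodynamic control, driven by loss of ethylene.

**Step 13**
Reactants: 25; 13
Product: 26 (2S,4R,5E,7E,12R)-15-(furan-3-yl)-2-hydroxy-N-methoxy-N,4,8,12-tetramethylpentadeca-5,7-dienamide
Conditions: Pd(dppf)Cl2 (5 mol %), K3PO4, THF/H2O, rt → 45 °C
Reagents that add atoms: none
Why: Suzuki–Miyaura sp2–sp2 coupling proceeds with retention of both alkene geometries and tolerates the free hydroxy amide and the furan.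

**Step 14**
Reactants: 26
Product: 27 (4S,6R,7E,9E,14R)-17-(furan-3-yl)-4-hydroxy-6,10,14-trimethylheptadeca-7,9-dien-3-one
Conditions: EtMgBr (4 equiv), THF, −20 → 0 °C; aq. NH4Cl
Reagents that add atoms: ethylmagnesium bromide, CC[Mg]Br
Why: Weinreb ketone synthesis, in which the magnesium alkoxide of the free hydroxyl and the N-methoxy group hold a stable tetrahedral chelate that collapses to the ethyl ketone only on work-up, as is known for unprotected lactate-type Weinreb amides.

**Step 15**
Reactants: 27
Product: 28 (4S,6R,7E,9E,14R)-17-(furan-3-yl)-6,10,14-trimethyl-3-oxoheptadeca-7,9-dien-4-yl 4-methylbenzenesulfonate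
Conditions: Ts2O, pyridine, CH2Cl2, 0 °C → rt
Reagents that add atoms: 4-methylbenzenesulfonic anhydride, Cc1ccc(cc1)S(=O)(=O)OS(=O)(=O)c1ccc(C)cc1
Why: O-Sulfonylation of the secondary α-hydroxy ketone with the anhydride retains configuration at carbon and avoids chloride, which could displace the activated α-keto tosylate.

**Step 16**
Reactants: 28
Product: 30 (5R)-5-[(2R,3E,5E,10R)-13-(furan-3-yl)-2,6,10-trimethyltrideca-3,5-dien-1-yl]-4-hydroxy-3-methylfuran-2(5H)-one, via magnesium ketocarboxylate 29 (not isolated)
Conditions: CO2 (1 atm), Mg(OSO2CF3)2 (2 equiv), i-Pr2NEt (4 equiv), MeCN, 0 → 40 °C; aq. citric acid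
Reagents that add atoms: carbon dioxide, O=C=O
Why: Proposed new method: the divalent magnesium salt and the hindered amine enolize the ketone on its ethyl side, the magnesium enolate adds to CO2 at carbon to give the ketocarboxylate 29, and a carboxylate oxygen then displaces the tosylate at the other α carbon, so that CO2 delivers both the lactone carbonyl and the ring oxygen in a formal [3+2] union with a ketone that is nucleophilic at one α carbon and electrophilic at the other. The closest known reaction types are the carboxylation of ketones with CO2 under a magnesium salt and a tertiary amine, and the lactonization of 4-halo-3-oxo esters to tetronic acids; their merger on an α′-sulfonyloxy ketone has not been described. The furanone ring closes in the 5-exo-tet mode, the sulfonate leaving outside the ring. The only stereocenter formed, C5, is controlled by the substrate alone: backside SN2 attack inverts the 4S tosylate to 5R, and C3 ends as an sp2 enol carbon. The step needs enolization at the ethyl CH2 and not at the C–H under the tosylate, which the known α′ preference of α-oxygenated ethyl ketones under soft enolization should secure, and it needs the absence of halide or other external nucleophiles (triflate counter-ion, non-nucleophilic amine, a sulfonate without acidic α-hydrogens), so that no double inversion or sultone formation can occur, while the CO2 atmosphere traps the enolate before a Favorskii-type 1,3-elimination. If CO2 were taken up at the enolate oxygen instead, tosylate displacement to the alkylidene cyclic carbonate and a 1,3 oxygen-to-carbon carboxyl shift would lead to the same product.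

**Compound list**

1 | (6S)-8-bromo-2,6-dimethyloct-2-ene, (S)-citronellyl bromide | BrCC[C@@H](C)CCC=C(C)C | starting material
2 | tri(propan-2-yl)(prop-1-yn-1-yl)silane | CC#C[Si](C(C)C)(C(C)C)C(C)C | starting material
3 | {3-[tri(propan-2-yl)silyl]prop-2-yn-1-yl}lithium | [Li]CC#C[Si](C(C)C)(C(C)C)C(C)C | intermediate
4 | [(6R)-6,10-dimethylundec-9-en-1-yn-1-yl]tri(propan-2-yl)silane | CC(C)[Si](C(C)C)(C(C)C)C#CCCC[C@@H](C)CCC=C(C)C | intermediate
5 | (4R)-4-methyl-9-[tri(propan-2-yl)silyl]non-8-ynal | CC(C)[Si](C(C)C)(C(C)C)C#CCCC[C@@H](C)CCC=O | intermediate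
6 | (4R)-4-methyl-9-[tri(propan-2-yl)silyl]non-8-yn-1-ol | CC(C)[Si](C(C)C)(C(C)C)C#CCCC[C@@H](C)CCCO | intermediate
7 | [(6R)-9-iodo-6-methylnon-1-yn-1-yl]tri(propan-2-yl)silane | CC(C)[Si](C(C)C)(C(C)C)C#CCCC[C@@H](C)CCCI | intermediate
8 | 3-bromofuran | Brc1ccoc1 | starting material
9 | {(4R)-4-methyl-9-[tri(propan-2-yl)silyl]non-8-yn-1-yl}zinc iodide | CC(C)[Si](C(C)C)(C(C)C)C#CCCC[C@@H](C)CCC[Zn]I | intermediate
10 | [(6S)-9-(furan-3-yl)-6-methylnon-1-yn-1-yl]tri(propan-2-yl)silane | CC(C)[Si](C(C)C)(C(C)C)C#CCCC[C@@H](C)CCCc1ccoc1 | intermediate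
11 | 3-[(4R)-4-methylnon-8-yn-1-yl]furan | C#CCCC[C@@H](C)CCCc1ccoc1 | intermediate
12 | [(1E,6S)-9-(furan-3-yl)-2,6-dimethylnon-1-en-1-yl]dimethylalumane | C[Al](C)/C=C(\C)CCC[C@@H](C)CCCc1ccoc1 | intermediate
13 | 3-[(4S,8E)-9-iodo-4,8-dimethylnon-8-en-1-yl]furan | I/C=C(\C)CCC[C@@H](C)CCCc1ccoc1 | intermediate
14 | (3R)-3,7-dimethylocta-1,6-diene, (R)-β-citronellene | CC(C)=CCC[C@@H](C)C=C | starting material
15 | 2,2-dimethyl-3-[(3R)-3-methylpent-4-en-1-yl]oxirane (both epimers at the oxirane carbon) | CC1(C)OC1CC[C@@H](C)C=C | intermediate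
16 | (4R)-4-methylhex-5-enal | O=CCC[C@@H](C)C=C | intermediate
17 | (4R)-4-methylhex-5-enoic acid | OC(=O)CC[C@@H](C)C=C | intermediate
18 | (4S)-4-benzyl-1,3-oxazolidin-2-one | O=C1OC[C@H](Cc2ccccc2)N1 | starting material
19 | 2,2-dimethylpropanoic (4R)-4-methylhex-5-enoic anhydride | CC(C)(C)C(=O)OC(=O)CC[C@@H](C)C=C | intermediate
20 | (4S)-4-benzyl-3-[(4R)-4-methylhex-5-enoyl]-1,3-oxazolidin-2-one | O=C1OC[C@H](Cc2ccccc2)N1C(=O)CC[C@@H](C)C=C | intermediate
21 | sodium (1Z,4R)-1-[(4S)-4-benzyl-2-oxo-1,3-oxazolidin-3-yl]-4-methylhexa-1,5-dien-1-olate | O=C1OC[C@H](Cc2ccccc2)N1/C([O-])=C/C[C@@H](C)C=C.[Na+] | intermediate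
22 | (4S)-4-benzyl-3-[(2S,4R)-2-hydroxy-4-methylhex-5-enoyl]-1,3-oxazolidin-2-one | O=C1OC[C@H](Cc2ccccc2)N1C(=O)[C@@H](O)C[C@@H](C)C=C | intermediate
23 | (2S,4R)-2-hydroxy-N-methoxy-N,4-dimethylhex-5-enamide | CON(C)C(=O)[C@@H](O)C[C@@H](C)C=C | intermediate
24 | 4,4,5,5-tetramethyl-2-vinyl-1,3,2-dioxaborolane | C=CB1OC(C)(C)C(C)(C)O1 | starting material
25 | (2S,4R,5E)-2-hydroxy-N-methoxy-N,4-dimethyl-6-(4,4,5,5-tetramethyl-1,3,2-dioxaborolan-2-yl)hex-5-enamide | CON(C)C(=O)[C@@H](O)C[C@@H](C)/C=C/B1OC(C)(C)C(C)(C)O1 | intermediate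
26 | (2S,4R,5E,7E,12R)-15-(furan-3-yl)-2-hydroxy-N-methoxy-N,4,8,12-tetramethylpentadeca-5,7-dienamide | CON(C)C(=O)[C@@H](O)C[C@@H](C)/C=C/C=C(\C)CCC[C@@H](C)CCCc1ccoc1 | intermediate
27 | (4S,6R,7E,9E,14R)-17-(furan-3-yl)-4-hydroxy-6,10,14-trimethylheptadeca-7,9-dien-3-one | CCC(=O)[C@@H](O)C[C@@H](C)/C=C/C=C(\C)CCC[C@@H](C)CCCc1ccoc1 | intermediate
28 | (4S,6R,7E,9E,14R)-17-(furan-3-yl)-6,10,14-trimethyl-3-oxoheptadeca-7,9-dien-4-yl 4-methylbenzenesulfonate | CCC(=O)[C@@H](OS(=O)(=O)c1ccc(C)cc1)C[C@@H](C)/C=C/C=C(\C)CCC[C@@H](C)CCCc1ccoc1 | intermediate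
29 | magnesium salt (chelated enolate carboxylate) of (4S,6R,7E,9E,14R)-17-(furan-3-yl)-2,6,10,14-tetramethyl-3-oxo-4-(tosyloxy)heptadeca-7,9-dienoic acid | CC(C([O-])=O)=C([O-])[C@@H](OS(=O)(=O)c1ccc(C)cc1)C[C@@H](C)/C=C/C=C(\C)CCC[C@@H](C)CCCc1ccoc1.[Mg+2] | intermediate
30 | (5R)-5-[(2R,3E,5E,10R)-13-(furan-3-yl)-2,6,10-trimethyltrideca-3,5-dien-1-yl]-4-hydroxy-3-methylfuran-2(5H)-one | CC1=C(O)[C@@H](C[C@@H](C)/C=C/C=C(\C)CCC[C@@H](C)CCCc2ccoc2)OC1=O | target

**Step count and risks**

Total: 16 steps. Longest linear sequence: 10 steps (steps 7–16 from 14; the branch from 1 through steps 1–6 and 13–16 is equally long).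

Steps most likely to fail:

1. Step 16 (the new method). Three processes could spoil it. The configuration at the tosylate carbon could be lost, either by enolization toward that carbon or by ionization of the enolate to an oxyallyl cation before closure. The magnesium chelate could hold the carboxylate on the side away from C5 and stall the closure. The carboxylation could revert, so that decarboxylation on work-up returns the ketone. Fallback with known chemistry, setting out from 26: Mitsunobu esterification with propanoic acid (PPh3, DIAD, THF, 0 °C) should invert the carbinol and give (2R,4R,5E,7E,12R)-15-(furan-3-yl)-1-[methoxy(methyl)amino]-4,8,12-trimethyl-1-oxopentadeca-5,7-dien-2-yl propanoate F1. Treatment with LiN(SiMe3)2 (THF, −78 → 0 °C) should then close the ring by a Dieckmann-type acylation of the propanoate enolate by the Weinreb amide carbonyl, the O1–C5 bond being already in place with the 5R configuration. Acid work-up returns to the route at 30; steps 14–16 are not needed.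

2. Step 12. Cross-metathesis at the allylically branched terminal alkene could be slow, with homodimerization of either partner, erosion of E selectivity, or sequestration of the catalyst by the hydroxy amide. Fallback setting out from 23: ozonolysis of the vinyl group (O3, CH2Cl2, −78 °C; PPh3) should give (2S,4R)-2-hydroxy-N-methoxy-N,4-dimethyl-5-oxopentanamide F2, present largely as its five-membered lactol. Takai–Utimoto boron olefination (CrCl2, Cl2CHBpin, LiI, THF) should convert it to the E alkenylboronate and so return to the route at 25.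

3. Step 6. The carbometalation could be incomplete or less regioselective, or the Lewis-acidic aluminium reagent or iodine could attack the furan. Fallback setting out from 11: copper-catalysed syn methylboration (CuCl, Xantphos, NaOt-Bu, B2pin2, MeI, THF, rt) should give 2-[(1E,6R)-9-(furan-3-yl)-2,6-dimethylnon-1-en-1-yl]-4,4,5,5-tetramethyl-1,3,2-dioxaborolane F3, with boron at the terminus and cis to the new methyl. Ipso-iododeboronation with retention (NaOH then I2, THF/H2O, 0 °C) returns to the route at 13.

**Further compounds**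

F1 | step 16 | (2R,4R,5E,7E,12R)-15-(furan-3-yl)-1-[methoxy(methyl)amino]-4,8,12-trimethyl-1-oxopentadeca-5,7-dien-2-yl propanoate | CON(C)C(=O)[C@H](OC(=O)CC)C[C@@H](C)/C=C/C=C(\C)CCC[C@@H](C)CCCc1ccoc1
F2 | step 12 | (2S,4R)-2-hydroxy-N-methoxy-N,4-dimethyl-5-oxopentanamide | CON(C)C(=O)[C@@H](O)C[C@@H](C)C=O
F3 | step 6 | 2-[(1E,6R)-9-(furan-3-yl)-2,6-dimethylnon-1-en-1-yl]-4,4,5,5-tetramethyl-1,3,2-dioxaborolane | CC1(C)OB(/C=C(\C)CCC[C@@H](C)CCCc2ccoc2)OC1(C)C
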